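**Late rates.** Over the last two readings of the spring and dawn runs, 1.67 d to 2.50 d, the rate at which L (monomer in chains) forms per unit of E (dissolved monomer) can be read as a pseudo-first-order constant, the inverse of a time constant. E comes from the solid J. The spring run reads 0.106 d⁻¹ and the dawn run 0.647 d⁻¹.

| setting | spring | winter | dawn | flask |
|---|---|---|---|---|
| J | 0.12 M | 0.18 M | 0.24 M | 0.24 M |
| G | 1 mol% | 1 mol% | 2 mol% | 1 mol% |
| D | 0.66 mM | 0.66 mM | 0.66 mM | 0.66 mM |
| remark | run made earlier | run made earlier | run made earlier |  |
| time |  |  |  | 4.0 d |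

| run | time / d | L / % | E / % |
|---|---|---|---|
| spring | 0.333 | 0 | 31.6 |
| spring | 0.833 | 0 | 62.6 |
| spring | 1.67 | 3.8 | 86.9 |
| spring | 2.50 | 11.5 | 88.8 |
| winter | 0.208 | 0.2 | 14.9 |
| winter | 0.417 | 0 | 25.5 |
| winter | 1.04 | 2.4 | 46.9 |
| winter | 2.50 | 15.3 | 58.9 |
| dawn | 0.625 | 0.9 | 24.0 |
| dawn | 1.25 | 6.9 | 33.8 |
| dawn | 1.67 | 14.3 | 35.3 |
| dawn | 2.50 | 32.8 | 33.6 |

(readings scatter by 0.5 percentage points)

- J is a solid; its amount is given per volume of the solution
- at the start none of J is in solution
- E is what J becomes in solution

- theta: doubling the dissolution coefficient of J, all else as stated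
- epsilon: doubling the amount of G, all else as stated
- alpha: doubling the solubility of J, all else as stated

* how much L there is at 4.0 d, in percent of the J charged
* concentration of E in solution at 10 h, in percent of saturation
* the change that raises the amount of L at 4.0 d, in percent of the J charged most ("none" if none brings more than 2 percentage points) (theta / epsilon / alpha / none)
* amount of L at 4.0 d, in percent of the J charged, after theta

**The puzzle.** The dawn run holds 4.00 times the initiator G of the spring run, yet its constant reads 6.10 times that of the spring run.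

**The surplus.** My reckoning supposes that D takes G one for one, quickly, and counts what remains. In this flask that is 1.74 mM: the surplus S, G charged minus D charged. The spring run has 0.540 mM and the dawn run 4.14 mM, a ratio of 7.67, and the ratio read from the constants lies between this one and the ratio of the G charged. The constant per unit of S reads 0.196 d⁻¹ mM⁻¹ and 0.156 d⁻¹ mM⁻¹. Their mean gives this flask about 0.306 d⁻¹ over the same window.

**The forecast.** Among its grounds is this: "L appears after an induction period that shortens as G rises". It gives 38% (32% to 44%), 35%, epsilon and 45%.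

    G + D → X (k = 9.60 M⁻¹ s⁻¹)
    E + Q → L + Q, rate k2*[Q]*[E] (k = 0.00280 M⁻¹ s⁻¹)
    E + G → Q + L (k = 9.40 × 10⁻⁵ M⁻¹ s⁻¹)
    J ⇌ E, rate k4*(cs4 - [E]) while solid is left; crystals form when [E] > cs4 (solubility = 0.130 M, k = 1.20 × 10⁻⁵ s⁻¹)

**The result.** The flask gives 39.5%, 34.9%, epsilon and 51.4%, against the forecast's 45% for the last. Here Q is the living end and X the product of G with D. At 4.00 d the G left, 0.113 mM, plus Q, 1.63 mM, make 1.74 mM, which matches S. Now take a neighbouring flask, the same recipe with D at 2.60 mM: its S is −0.200 mM. There the D left is 0.200 mM, the G left is 0%, and L is 0%.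

The runs are simulated for an exercise; noise was put on by code.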